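**Assumptions:** compound 1 is taken as a catalogue compound. If step 7 gives both alkene isomers of 11, the mixture is carried on, because the alkene geometry is lost in step 8.

## Analysis of the target

The target is a diaryl ether of two pentyl-substituted polyketide arenes: a 6-hydroxy-3-pentylisocoumarin (benzo ring A with its fused pyranone, atoms C1 to C8a) and an olivetolic acid unit (ring B, C1' to C6'), joined by an oxygen between C8 of ring A and C5' of ring B. It has no stereocentre and no double bond whose configuration must be set, so the task is one of connectivity and of bringing sensitive groups through. Ring B is substituted at five of its six carbons (C1' carboxyl, C2' and C4' hydroxyl, C5' aryloxy, C6' pentyl; only C3' carries hydrogen), and its ether oxygen is flanked by the pentyl group and a hydroxyl, while on ring A the same oxygen lies ortho to the lactone carbonyl. A direct aryl–oxygen coupling between two such crowded, electron-rich rings is the bond that is hard to make, and this is the main difficulty. The sensitive groups are the ring B acid (a β-resorcylic acid that decarboxylates on heating or in acid), the isocoumarin (an enol lactone that alkoxide or hydroxide opens and whose C3=C4 bond can be reduced) and three free phenols. The strategy rests on ring B: C1' to C6' are an olivetolate with one extra oxygen on C5', and in a malonate–enone construction of an olivetolate C5' is the α-carbon of the enone, which can carry its oxygen as an O-alkyl (vinyl) substituent before the ring exists. The ether is therefore made as a bond from a ring A phenol oxygen to an sp3 carbon, and ring B is then grown around it by forming C1'–C6' and C2'–C3'.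

## Retrosynthetic reasoning

**17 to 16.** The two O–benzyl bonds are cut last. A benzyl ester on ring B and a benzyl ether on C6 fall together under neutral hydrogenolysis, so the decarboxylation-prone acid appears only in the final flask. The forward step must spare the C3=C4 bond of the lactone.

**16 to 15.** The lactone bond O2–C3 is cut, which leads back to an ortho-alkynyl tert-butyl benzoate. The alkyne already holds C3, C4 and the pentyl chain, and unlike the lactone it is inert to the enolate chemistry needed for ring B. The forward step has to close in the 6-endo sense and shed the tert-butyl group without touching the ring B benzyl ester.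

**15 to 11 and 12.** Ring B is cut at C1'–C6' and C2'–C3', and one unsaturation is removed. This gives the α-aryloxy enone 11 and the malonate 12. Cutting here, and not at the aryl–oxygen bond, removes the hindered diaryl ether coupling altogether and builds all six ring B carbons with their substituents in one flask. The forward reaction needs conjugate addition to an enone that carries a donor on its α-carbon, ring closure by the methyl ketone enolate only, and a dehydrogenation that leaves the alkyne and the tert-butyl ester of ring A alone.

**11 to 9 and 10.** The C3=C4 double bond of the enone is cut by a phosphonate olefination, with the aldehyde 10 bringing the pentyl chain. This places the double bond on the aryloxy-bearing carbon without ambiguity, which an aldol condensation of an aryloxy ketone would not guarantee.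

**9 to 7 and 8.** The bond between the ether oxygen and the future C5' is cut. In the forward direction the phenol 7 captures the carbenoid derived from 8. The phenol has a single ortho substituent and reacts through oxygen, so no aryl carbon–oxygen coupling is needed.

**7 to 6 to 5.** The tert-butyl ester is wanted for steps 8 and 9 but cannot be introduced by acyl substitution at a carbonyl with two ortho substituents. It is therefore made by O-alkylation of the carboxylate of 6, and 6 comes from hydrolysis of the acetonide 5, which frees the acid and the phenol together.

**5 to 3 and 4, then 3 to 2 to 1.** The aryl–alkynyl bond is cut (cross-coupling of the triflate 3 with the alkyne 4). The triflate comes from the chelated phenol of 2, and 2 from 1 by alkylation of the unchelated phenol. The acetonide of 1 differentiates the three oxygens of the starting arene from the outset.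

## Alternatives that were turned down

**Alternative 1:** The disconnection is the C5–C6 bond of ring A, with the pyranone and a complete, benzyl-protected ring B already present. In the forward key step a base removes a proton from the methyl group on C4 of a 6-pentyl-2-pyranone (the future C5). The extended enolate attacks the ester carbon of a β-aryloxyacrylate side chain on pyranone C3 (the future C6), methoxide leaves, and enolisation gives benzyl 4,6-bis(benzyloxy)-3-[(6-hydroxy-1-oxo-3-pentyl-1H-isochromen-8-yl)oxy]-2-pentylbenzoate (A1).
- For: the lactone and the pentyl chain are fixed before ring A exists, so no 6-endo versus 5-exo question arises, and A1 is one hydrogenolysis from the target. On the endgame this alternative is stronger than the chosen route.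
- Against: the aryl vinyl ether must come from conjugate addition of the ring B phenol benzyl 4,6-bis(benzyloxy)-3-hydroxy-2-pentylbenzoate (A2) to a pyranonyl alkynoate. A2 has its hydroxyl between a pentyl and a benzyloxy group and is a poor nucleophile, and it needs several steps of its own, including an oxidation of an olivetolate at C5'. The acrylate must have its ester cis to the pyranone to cyclise, which the addition does not control. Bases strong enough to deprotonate the methyl group also attack 2-pyranones.
- Comparison: the chosen strategy gives up the shorter endgame, but it needs no preformed ring B, makes the ether at an unhindered ring A phenol, and builds ring B by a classical annulation, so it should be shorter overall.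

**Alternative 2:** The disconnection is the C4a–C8a bond of ring A, whose carbons are stored in a 4-aryloxy-2-pyranone with a ketal-protected keto side chain. In the forward key step methoxide opens the pyranone to an enoate, the dienolate carbon (future C8a) adds to the side-chain ketone (future C4a), and loss of water with enolisation gives benzyl 4,6-bis(benzyloxy)-3-{5-hydroxy-2-(methoxycarbonyl)-3-[(2-pentyl-1,3-dioxolan-2-yl)methyl]phenoxy}-2-pentylbenzoate (A3).
- For: the folding is biomimetic and sets the ring A oxygen pattern automatically. A3 carries a masked 2-oxoheptyl group next to the ester, so acid would unmask and lactonise it with no regiochemical choice. On that point it is stronger than the alkyne closure of the chosen route.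
- Against: a 4-aryloxy-2-pyranone is a vinylogous aryl ester, and methoxide can add at C4 and expel the phenoxide of A2, which destroys the ether. In the chosen key step the aryloxy group sits on a carbon from which no such elimination is possible. The pyranone has further electrophilic sites, A2 must first be attached to an activated pyranone C4 as a hindered nucleophile, and A3 still needs ketal removal, lactonisation and debenzylation.
- Comparison: the chosen strategy offers a key step whose aryloxy group is structurally safe, and does not depend on A2.

**Alternative 3:** The disconnection cuts C4a–C4 and C8a–C1, so both carbon substituents of ring A are placed on an aryne at once. In the forward key step fluoride releases the aryne from an ortho-silyl aryl triflate that already carries the ring B aryloxy group and a benzyloxy group. A malonic diester enolate adds, closes to a four-membered alkoxide and fragments (formal insertion into a C–C bond), giving benzyl 4,6-bis(benzyloxy)-3-[5-(benzyloxy)-2-(methoxycarbonyl)-3-(2-methoxy-2-oxoethyl)phenoxy]-2-pentylbenzoate (A4). No ring is formed.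
- For: the insertion is mild, and the oxygen next to the aryne steers the carbon nucleophile to the distal carbon, which puts the ester ortho to the ether as required. The aryne step is probably more predictable than the annulation of the chosen route.
- Against: the ether must exist before the aryne, so A2 has to be joined to an arene by a hindered aryl–oxygen coupling, the very bond the chosen route avoids. The aryne precursor takes several steps. A4 still lacks C3 and the pentyl chain, so selective hydrolysis of one of two methyl esters, acylation with a six-carbon unit, decarboxylation and cyclisation must follow, classically under heat that the ring B ester may not bear.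
- Comparison: the chosen strategy has a riskier single step but no aryl–oxygen coupling and a clearly shorter sequence.

Key step: step 8

## Route

Step 1
Reactants: 1 5,7-dihydroxy-2,2-dimethyl-4H-1,3-benzodioxin-4-one
Product: 2 7-(benzyloxy)-5-hydroxy-2,2-dimethyl-4H-1,3-benzodioxin-4-one
Conditions: BnBr (1.05 equiv), K2CO3 (1.1 equiv), acetone, rt
Reagents that add atoms: benzyl bromide, BrCc1ccccc1
Why: Williamson etherification; the C5 hydroxyl is held in a hydrogen bond to the C4 carbonyl and is the less acidic one, so one equivalent of base and halide should alkylate the C7 hydroxyl selectively.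

Step 2
Reactants: 2 7-(benzyloxy)-5-hydroxy-2,2-dimethyl-4H-1,3-benzodioxin-4-one
Product: 3 7-(benzyloxy)-2,2-dimethyl-4-oxo-4H-1,3-benzodioxin-5-yl trifluoromethanesulfonate
Conditions: Tf2O, pyridine, CH2Cl2, 0 °C
Reagents that add atoms: trifluoromethanesulfonic anhydride, O=S(=O)(OS(=O)(=O)C(F)(F)F)C(F)(F)F
Why: O-sulfonylation of the only remaining hydroxyl turns C5–O into a leaving group for cross-coupling; no other nucleophilic site is present.

Step 3
Reactants: 3 7-(benzyloxy)-2,2-dimethyl-4-oxo-4H-1,3-benzodioxin-5-yl trifluoromethanesulfonate; 4 hept-1-yne
Product: 5 7-(benzyloxy)-5-(hept-1-yn-1-yl)-2,2-dimethyl-4H-1,3-benzodioxin-4-one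
Conditions: PdCl2(PPh3)2 (5 mol%), CuI (10 mol%), Et3N, DMF, 60 °C
Reagents that add atoms: none
Why: Sonogashira coupling; the ortho carbonyl activates the triflate for oxidative addition, and the acetonide keeps the acid and the second phenol masked so that nothing can add to the new alkyne.

Step 4
Reactants: 5 7-(benzyloxy)-5-(hept-1-yn-1-yl)-2,2-dimethyl-4H-1,3-benzodioxin-4-one
Product: 6 4-(benzyloxy)-2-(hept-1-yn-1-yl)-6-hydroxybenzoic acid
Conditions: KOH, THF/H2O, 50 °C; then cold 1 M HCl to pH 3
Reagents that add atoms: potassium hydroxide, [K+].[OH-]
Why: Saponification of the acylal-type lactone: hydroxide attacks C4 and the hemiketal fragment collapses to acetone and the phenoxide. Aqueous hydroxide at this temperature should not isomerise the alkyne, and cold acidification limits decarboxylation of the salicylic acid.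

Step 5
Reactants: 6 4-(benzyloxy)-2-(hept-1-yn-1-yl)-6-hydroxybenzoic acid
Product: 7 tert-butyl 4-(benzyloxy)-2-(hept-1-yn-1-yl)-6-hydroxybenzoate
Conditions: tert-butyl 2,2,2-trichloroacetimidate (2.5 equiv), CH2Cl2/cyclohexane, rt
Reagents that add atoms: tert-butyl 2,2,2-trichloroacetimidate, CC(C)(C)OC(=N)C(Cl)(Cl)Cl
Why: Imidate esterification: the acid protonates the imidate and the ion pair collapses by O-alkylation of the carboxylate, a path that is indifferent to the two ortho substituents. The hydrogen-bonded phenol is not acidic enough to react without added catalyst.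

Step 6
Reactants: 7 tert-butyl 4-(benzyloxy)-2-(hept-1-yn-1-yl)-6-hydroxybenzoate; 8 dimethyl (1-diazo-2-oxopropyl)phosphonate
Product: 9 tert-butyl 4-(benzyloxy)-2-{[1-(dimethoxyphosphoryl)-2-oxopropyl]oxy}-6-(hept-1-yn-1-yl)benzoate (racemate)
Conditions: Rh2(OAc)4 (2 mol%), toluene, 80 °C, slow addition of 8 (1.5 equiv)
Reagents that add atoms: none
Why: Rhodium carbenoid O–H insertion: the phenol oxygen captures the carbenoid from 8 and a proton shift gives the α-aryloxy β-ketophosphonate, so the ether oxygen is bonded to sp3 carbon without any aryl C–O coupling. Insertion into O–H should outrun addition to the internal alkyne; the new stereocentre forms as a racemate and is removed in step 7.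

Step 7
Reactants: 9 tert-butyl 4-(benzyloxy)-2-{[1-(dimethoxyphosphoryl)-2-oxopropyl]oxy}-6-(hept-1-yn-1-yl)benzoate (racemate); 10 hexanal
Product: 11 tert-butyl 4-(benzyloxy)-2-(hept-1-yn-1-yl)-6-{[(3Z)-2-oxonon-3-en-3-yl]oxy}benzoate
Conditions: NaH, THF, 0 °C; then 10, 0 °C to rt
Reagents that add atoms: none
Why: Horner–Wadsworth–Emmons olefination; the isomer with the pentyl group trans to the acetyl group (Z by the sequence rules) should predominate, and the geometry does not matter because both alkene carbons become ring B carbons. A hydride base without alkoxide avoids deacetylation of the β-ketophosphonate, and the tert-butyl ester is too hindered to be attacked by the stabilised carbanion.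

Step 8
Reactants: 11 tert-butyl 4-(benzyloxy)-2-(hept-1-yn-1-yl)-6-{[(3Z)-2-oxonon-3-en-3-yl]oxy}benzoate; 12 dibenzyl malonate
Product: 15 benzyl 3-[5-(benzyloxy)-2-(tert-butoxycarbonyl)-3-(hept-1-yn-1-yl)phenoxy]-4,6-dihydroxy-2-pentylbenzoate, via Michael adduct 13 (not isolated), via cyclohexane-1,3-dione 14 (not isolated)
Conditions: 12 (1.1 equiv), NaH (1.05 equiv), THF, 0 °C to 60 °C; then DMF, NaOAc (2 equiv), Br2 (1.0 equiv), 0 °C to 60 °C
Reagents that add atoms: none
Why: Sodio dibenzyl malonate adds 1,4 to the enone of 11 at C4 (bond C1'–C6') to give 13 as its malonate anion; proton exchange provides a small share of the methyl ketone enolate, which attacks one malonate ester in a 6-(enolendo)-exo-trig Claisen closure (bond C2'–C3') with loss of benzyl oxide, and deprotonation of the acidic dione 14 pulls both equilibria forward. The closest known reaction is the malonate–enone annulation to 5-substituted cyclohexane-1,3-diones followed by bromine dehydrogenation, the classical route to olivetolate esters. Bromine then reacts at the enol of 14, and loss of two molecules of HBr, taken up by acetate, gives the resorcinol ring; the three stereocentres of 14 (C1', C5', C6') form without control and all become sp2, so none has to be set. The first selectivity needed is ring closure by the methyl ketone enolate only: the more stabilised α-aryloxy enolate could reach a malonate ester only through a four-membered ring, and its attack on the ring A ester is hindered by the tert-butyl group and would give a non-enolisable, reversible product. The second is retention of the ether: the aryloxy group on C5' is α to the C4' carbonyl and β to no carbonyl, so no E1cB path can expel the ring A phenoxide. The third is chemoselective oxidation: one equivalent of bromine at 0 °C should be consumed by the enol far faster than by the ester-deactivated aryl alkyne, and the acetate buffer keeps the medium too weakly acidic to cleave the tert-butyl ester or to lactonise ring A.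

Step 9
Reactants: 15 benzyl 3-[5-(benzyloxy)-2-(tert-butoxycarbonyl)-3-(hept-1-yn-1-yl)phenoxy]-4,6-dihydroxy-2-pentylbenzoate
Product: 16 benzyl 3-{[6-(benzyloxy)-1-oxo-3-pentyl-1H-isochromen-8-yl]oxy}-4,6-dihydroxy-2-pentylbenzoate
Conditions: Ph3PAuCl (5 mol%), AgOTf (5 mol%), ClCH2CH2Cl, rt
Reagents that add atoms: none
Why: Gold-catalysed 6-endo-dig cyclisation of an ortho-alkynylbenzoate ester: the carbonyl oxygen of the tert-butyl ester attacks the gold-activated distal alkyne carbon, the tert-butyl group leaves as 2-methylpropene, and the released proton cleaves the vinyl–gold bond. A neutral carbonyl oxygen lying in the arene plane reaches the distal carbon better than the proximal one, which favours the isocoumarin over the alkylidene phthalide; the ring B benzyl ester has no alkyne within reach and should stay.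

Step 10
Reactants: 16 benzyl 3-{[6-(benzyloxy)-1-oxo-3-pentyl-1H-isochromen-8-yl]oxy}-4,6-dihydroxy-2-pentylbenzoate
Product: 17 4,6-dihydroxy-3-[(6-hydroxy-1-oxo-3-pentyl-1H-isochromen-8-yl)oxy]-2-pentylbenzoic acid
Conditions: H2 (1 atm), Pd/C (10 wt%), EtOAc, rt; stopped after two equivalents of H2
Reagents that add atoms: none
Why: Hydrogenolysis of the benzyl ether and the benzyl ester under neutral conditions at room temperature, which spares the decarboxylation-prone acid. The C3=C4 bond belongs to a conjugated enol lactone and should be reduced much more slowly than the O-benzyl groups are cleaved.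

## Compound list

1 | 5,7-dihydroxy-2,2-dimethyl-4H-1,3-benzodioxin-4-one | CC1(C)OC(=O)c2c(O)cc(O)cc2O1 | starting material
2 | 7-(benzyloxy)-5-hydroxy-2,2-dimethyl-4H-1,3-benzodioxin-4-one | CC1(C)OC(=O)c2c(O)cc(OCc3ccccc3)cc2O1 | intermediate
3 | 7-(benzyloxy)-2,2-dimethyl-4-oxo-4H-1,3-benzodioxin-5-yl trifluoromethanesulfonate | CC1(C)OC(=O)c2c(OS(=O)(=O)C(F)(F)F)cc(OCc3ccccc3)cc2O1 | intermediate
4 | hept-1-yne | C#CCCCCC | starting material
5 | 7-(benzyloxy)-5-(hept-1-yn-1-yl)-2,2-dimethyl-4H-1,3-benzodioxin-4-one | CCCCCC#Cc1cc(OCc2ccccc2)cc2OC(C)(C)OC(=O)c12 | intermediate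
6 | 4-(benzyloxy)-2-(hept-1-yn-1-yl)-6-hydroxybenzoic acid | CCCCCC#Cc1cc(OCc2ccccc2)cc(O)c1C(=O)O | intermediate
7 | tert-butyl 4-(benzyloxy)-2-(hept-1-yn-1-yl)-6-hydroxybenzoate | CCCCCC#Cc1cc(OCc2ccccc2)cc(O)c1C(=O)OC(C)(C)C | intermediate
8 | dimethyl (1-diazo-2-oxopropyl)phosphonate | COP(=O)(OC)C(=[N+]=[N-])C(C)=O | starting material
9 | tert-butyl 4-(benzyloxy)-2-{[1-(dimethoxyphosphoryl)-2-oxopropyl]oxy}-6-(hept-1-yn-1-yl)benzoate (racemate) | CCCCCC#Cc1cc(OCc2ccccc2)cc(OC(C(C)=O)P(=O)(OC)OC)c1C(=O)OC(C)(C)C | intermediate
10 | hexanal | CCCCCC=O | starting material
11 | tert-butyl 4-(benzyloxy)-2-(hept-1-yn-1-yl)-6-{[(3Z)-2-oxonon-3-en-3-yl]oxy}benzoate | CCCCC/C=C(\Oc1cc(OCc2ccccc2)cc(C#CCCCCC)c1C(=O)OC(C)(C)C)C(C)=O | intermediate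
12 | dibenzyl malonate (dibenzyl propanedioate) | O=C(CC(=O)OCc1ccccc1)OCc1ccccc1 | starting material
13 | dibenzyl 2-{3-[5-(benzyloxy)-2-(tert-butoxycarbonyl)-3-(hept-1-yn-1-yl)phenoxy]-2-oxononan-4-yl}propanedioate (diastereomer mixture, not isolated) | CCCCCC(C(Oc1cc(OCc2ccccc2)cc(C#CCCCCC)c1C(=O)OC(C)(C)C)C(C)=O)C(C(=O)OCc1ccccc1)C(=O)OCc1ccccc1 | intermediate
14 | benzyl 3-[5-(benzyloxy)-2-(tert-butoxycarbonyl)-3-(hept-1-yn-1-yl)phenoxy]-4,6-dioxo-2-pentylcyclohexane-1-carboxylate (diastereomer and enol mixture, not isolated) | CCCCCC1C(Oc2cc(OCc3ccccc3)cc(C#CCCCCC)c2C(=O)OC(C)(C)C)C(=O)CC(=O)C1C(=O)OCc1ccccc1 | intermediate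
15 | benzyl 3-[5-(benzyloxy)-2-(tert-butoxycarbonyl)-3-(hept-1-yn-1-yl)phenoxy]-4,6-dihydroxy-2-pentylbenzoate | CCCCCc1c(Oc2cc(OCc3ccccc3)cc(C#CCCCCC)c2C(=O)OC(C)(C)C)c(O)cc(O)c1C(=O)OCc1ccccc1 | intermediate
16 | benzyl 3-{[6-(benzyloxy)-1-oxo-3-pentyl-1H-isochromen-8-yl]oxy}-4,6-dihydroxy-2-pentylbenzoate | CCCCCc1cc2cc(OCc3ccccc3)cc(Oc3c(O)cc(O)c(C(=O)OCc4ccccc4)c3CCCCC)c2c(=O)o1 | intermediate
17 | 4,6-dihydroxy-3-[(6-hydroxy-1-oxo-3-pentyl-1H-isochromen-8-yl)oxy]-2-pentylbenzoic acid | CCCCCc1cc2cc(O)cc(Oc3c(O)cc(O)c(C(=O)O)c3CCCCC)c2c(=O)o1 | target

## Step count and least certain steps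

Total: 10 steps. Longest linear sequence: 10 steps (1 to 17); compounds 4, 8, 10 and 12 are bought and enter directly.

**Step 8 (key step).** Two processes are most likely to fail.
- The conjugate addition may be slow and reversible, because the α-aryloxy group donates into the alkene and the alkene is trisubstituted; prolonged heating would then favour retro-addition and decomposition.
- The dehydrogenation may go astray: transfer of electrophilic bromine to the alkynyl tert-butyl benzoate (bromolactonisation of ring A) or to C3' of the finished ring B, acid cleavage of the tert-butyl ester if the buffer is overrun, or bromination at C5' followed by loss of the ring A phenol.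
- Fallback: the sequence sets out from 14, which is isolated by acidifying the annulation mixture, with the bromine stage left out. LiN(iPr)2 (2.2 equiv, THF, −78 °C) should give the dianion, deprotonated at the enolised dione and at C1'. PhSeBr should selenenylate C1' anti to the C6' pentyl group and give benzyl 3-[5-(benzyloxy)-2-(tert-butoxycarbonyl)-3-(hept-1-yn-1-yl)phenoxy]-4,6-dioxo-2-pentyl-1-(phenylselanyl)cyclohexane-1-carboxylate F1. H2O2 (CH2Cl2, pyridine, 0 °C) oxidises selenium, the selenoxide leaves by syn-elimination with the cis hydrogen on C6', and tautomerisation returns the route to 15. No electrophilic halogen and no acid meet ring A in this sequence.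

**Step 6.** The carbenoid may be diverted, by Wolff rearrangement, by addition to the alkyne, or by slow capture at the hydrogen-bonded phenol.
- Fallback: the sequence sets out from 7 and replaces steps 6 and 7. (3E)-Non-3-en-2-one F2 is epoxidised with H2O2 and NaOH in methanol to racemic trans-3,4-epoxynonan-2-one F3. With Cs2CO3 in DMF at 60 °C the phenoxide of 7 should open F3 at C3, the carbon α to the carbonyl, to give tert-butyl 4-(benzyloxy)-2-(hept-1-yn-1-yl)-6-[(4-hydroxy-2-oxononan-3-yl)oxy]benzoate F4 (not isolated). F4 loses water by an E1cB path, and the route is rejoined at 11.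

**Step 9.** The ring may close at the proximal alkyne carbon (5-exo, giving an alkylidene phthalide), or the tert-butyl group may be lost incompletely or be captured by the electron-rich ring B.
- Fallback: the sequence sets out from 15. TFA in CH2Cl2 at 0 °C removes the tert-butyl group and gives 4-(benzyloxy)-2-{3-[(benzyloxy)carbonyl]-4,6-dihydroxy-2-pentylphenoxy}-6-(hept-1-yn-1-yl)benzoic acid F5. A catalytic amount of TfOH in CH2Cl2 then lactonises the free acid onto the alkyne; Brønsted-acid catalysis of ortho-alkynylbenzoic acids is known to favour the six-membered lactone. The route is rejoined at 16.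

**Step 10.** The C3=C4 bond of the isocoumarin may be reduced if the reaction runs on, and the acid may decarboxylate if the product is warmed during isolation.
- Fallback: the sequence sets out from 16. BCl3 with pentamethylbenzene in CH2Cl2 at −78 °C cleaves the benzyl ether and the benzyl ester by Lewis-acid dealkylation, with no hydrogen present, and leads directly to 17. It makes no compound beyond those listed (entry F0).

## Further compounds

F1 | step 8 | benzyl 3-[5-(benzyloxy)-2-(tert-butoxycarbonyl)-3-(hept-1-yn-1-yl)phenoxy]-4,6-dioxo-2-pentyl-1-(phenylselanyl)cyclohexane-1-carboxylate | CCCCCC1C(Oc2cc(OCc3ccccc3)cc(C#CCCCCC)c2C(=O)OC(C)(C)C)C(=O)CC(=O)C1([Se]c1ccccc1)C(=O)OCc1ccccc1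
F2 | step 6 | (3E)-non-3-en-2-one | CCCCC/C=C/C(C)=O
F3 | step 6 | rac-1-[(2R,3S)-3-pentyloxiran-2-yl]ethan-1-one (trans-3,4-epoxynonan-2-one) | CCCCC[C@@H]1O[C@H]1C(C)=O
F4 | step 6 | tert-butyl 4-(benzyloxy)-2-(hept-1-yn-1-yl)-6-[(4-hydroxy-2-oxononan-3-yl)oxy]benzoate (diastereomer mixture) | CCCCCC(O)C(Oc1cc(OCc2ccccc2)cc(C#CCCCCC)c1C(=O)OC(C)(C)C)C(C)=O
F5 | step 9 | 4-(benzyloxy)-2-{3-[(benzyloxy)carbonyl]-4,6-dihydroxy-2-pentylphenoxy}-6-(hept-1-yn-1-yl)benzoic acid | CCCCCc1c(Oc2cc(OCc3ccccc3)cc(C#CCCCCC)c2C(=O)O)c(O)cc(O)c1C(=O)OCc1ccccc1
F0 | step 10 | none | none
A1 | alternative 1 | benzyl 4,6-bis(benzyloxy)-3-[(6-hydroxy-1-oxo-3-pentyl-1H-isochromen-8-yl)oxy]-2-pentylbenzoate | CCCCCc1cc2cc(O)cc(Oc3c(OCc4ccccc4)cc(OCc4ccccc4)c(C(=O)OCc4ccccc4)c3CCCCC)c2c(=O)o1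
A2 | alternative 1 | benzyl 4,6-bis(benzyloxy)-3-hydroxy-2-pentylbenzoate | CCCCCc1c(O)c(OCc2ccccc2)cc(OCc2ccccc2)c1C(=O)OCc1ccccc1
A3 | alternative 2 | benzyl 4,6-bis(benzyloxy)-3-{5-hydroxy-2-(methoxycarbonyl)-3-[(2-pentyl-1,3-dioxolan-2-yl)methyl]phenoxy}-2-pentylbenzoate | CCCCCC1(Cc2cc(O)cc(Oc3c(OCc4ccccc4)cc(OCc4ccccc4)c(C(=O)OCc4ccccc4)c3CCCCC)c2C(=O)OC)OCCO1
A4 | alternative 3 | benzyl 4,6-bis(benzyloxy)-3-[5-(benzyloxy)-2-(methoxycarbonyl)-3-(2-methoxy-2-oxoethyl)phenoxy]-2-pentylbenzoate | COC(=O)Cc1cc(OCc2ccccc2)cc(Oc2c(OCc3ccccc3)cc(OCc3ccccc3)c(C(=O)OCc3ccccc3)c2CCCCC)c1C(=O)OC
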